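## Retrosynthetic overview

1. Numbering: ring A = C6 (spiro), C7 (=C14H2), C8, C9 (OH), C10 (Br), C11 (two methyls). Ring B = C6, C1, C2 (Br), C3 (Cl and the C15 methyl), C4, C5.
2. The strategy rests on the vicinal pair C2(Br)/C3(Cl,CH3) of ring B. Each of these carbons is read as a former carbonyl carbon: C2 as an aldehyde on the C1 arm of C6, and C3 as a methyl ketone on the C5–C4 arm. C2–C3 is therefore the bond to make.
3. Target ⇒ C9 ketone reduction, C7=C8 to C7=C14 deconjugation and C10 bromination ⇒ 2-bromo-3-chloro enone ⇒ (Cl at C3 with retention, Br at C2 with inversion through a cyclic sulfate) cis-2,3-diol enone ⇒ (CH3Li/CeCl3, then acid) cis-diol vinylogous ester.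
4. cis-Diol ⇒ SmI2 pinacol closure of ring B ⇒ keto aldehyde ⇒ double oxidative cleavage of a C6 allyl/3-methylbut-3-enyl diene ⇒ Pd-catalysed decarboxylative allylation (sets C6) ⇒ alkylated dimedone isobutyl vinylogous ester.
5. Ring order: ring A comes with dimedone, and ring B is closed in step 7.

Key step: step 7

Assumption: the sense of induction of the (S)-configured phosphinooxazoline is taken from its behaviour with 2-alkylcyclohexanone enolates, which maps onto 6R in step 5; if the hindered enolate responds in the opposite sense, the (R)-ligand is used.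

## Route

Step 1
Reactants: 1 dimedone (5,5-dimethylcyclohexane-1,3-dione); 2 2-methylpropan-1-ol
Product: 3 3-isobutoxy-5,5-dimethylcyclohex-2-en-1-one
Conditions: p-TsOH·H2O (cat.), toluene, reflux, Dean–Stark
Reagents that add atoms: 2-methylpropan-1-ol, CC(C)CO
Why: Acid-catalysed condensation of a cyclic 1,3-dione with an alcohol (vinylogous esterification) is driven by azeotropic removal of water, and no stereocentre is formed.

Step 2
Reactants: 4 3-methylbut-3-en-1-ol
Product: 5 4-iodo-2-methylbut-1-ene
Conditions: I2, PPh3, imidazole, CH2Cl2, 0 °C to rt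
Reagents that add atoms: iodine, II
Why: Appel-type iodination turns the primary alcohol into the iodide through its alkoxyphosphonium salt without touching the 1,1-disubstituted alkene.

Step 3
Reactants: 3 3-isobutoxy-5,5-dimethylcyclohex-2-en-1-one; 5 4-iodo-2-methylbut-1-ene
Product: 7 rac-3-isobutoxy-5,5-dimethyl-6-(3-methylbut-3-en-1-yl)cyclohex-2-en-1-one, via lithium enolate 6 (not isolated)
Conditions: LiN(i-Pr)2, THF, −78 °C; then 5, −78 °C to rt
Reagents that add atoms: 4-iodo-2-methylbut-1-ene, C=C(C)CCI
Why: Kinetic α′-deprotonation of the vinylogous ester (Stork–Danheiser alkylation) gives the cross-conjugated enolate, which the primary iodide alkylates at C6; the 1,1-disubstituted alkene serves as a masked C3 methyl ketone, so no acid-labile ketal has to be put on or taken off beside the acid-sensitive vinylogous ester, and the racemic C6 centre is erased in step 4.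

Step 4
Reactants: 7 rac-3-isobutoxy-5,5-dimethyl-6-(3-methylbut-3-en-1-yl)cyclohex-2-en-1-one; 8 allyl chloroformate
Product: 10 allyl 5-isobutoxy-3,3-dimethyl-2-(3-methylbut-3-en-1-yl)cyclohexa-1,5-dien-1-yl carbonate, via lithium enolate 9 (not isolated)
Conditions: LiN(i-Pr)2, TMEDA, THF, −78 to 0 °C; then allyl chloroformate, −78 °C
Reagents that add atoms: allyl chloroformate, C=CCOC(Cl)=O
Why: The fully substituted C6=C7 enolate, walled in by C11, is acylated on oxygen by the hard chloroformate (O-acylation of a hindered enolate, helped by TMEDA), which fixes the enolate regiochemistry for step 5.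

Step 5
Reactants: 10 allyl enol carbonate
Product: 11 (R)-6-allyl-3-isobutoxy-5,5-dimethyl-6-(3-methylbut-3-en-1-yl)cyclohex-2-en-1-one
Conditions: Pd2(dba)3 (5 mol %), (S)-(CF3)3-t-BuPHOX [(S)-4-tert-butyl-2-{2-[bis(4-trifluoromethylphenyl)phosphanyl]-5-(trifluoromethyl)phenyl}-4,5-dihydrooxazole, 12.5 mol %], toluene, 20 °C
Reagents that add atoms: none
Why: In this decarboxylative asymmetric allylic alkylation (Tsuji–Trost type), zerovalent palladium ionises the allyl carbonate, CO2 is lost, and the tetrasubstituted enolate couples with the allyl group inside the chiral P,N-ligand pocket, which sets quaternary C6 as R, while the electron-poor ligand speeds the hindered C–C coupling.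

Step 6
Reactants: 11 (R)-6-allyl-3-isobutoxy-5,5-dimethyl-6-(3-methylbut-3-en-1-yl)cyclohex-2-en-1-one
Product: 13 (R)-2-[4-isobutoxy-6,6-dimethyl-2-oxo-1-(3-oxobutyl)cyclohex-3-en-1-yl]acetaldehyde, via tetraol 12 (not isolated)
Conditions: OsO4 (2 mol %), NaIO4 (6 equiv), 2,6-lutidine, dioxane/H2O, rt
Reagents that add atoms: osmium tetroxide, O=[Os](=O)(=O)=O; sodium periodate, [Na+].[O-]I(=O)(=O)=O
Why: Lemieux–Johnson oxidation converts the monosubstituted alkene into the C2 aldehyde and the 1,1-disubstituted alkene into the C3 methyl ketone in one operation, while the trisubstituted C8=C9 alkene is deactivated by conjugation with C7=O and is shielded, 2,6-lutidine keeps the medium too mild for aldol closure, and C6 is untouched.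

Step 7
Reactants: 13 (R)-2-[4-isobutoxy-6,6-dimethyl-2-oxo-1-(3-oxobutyl)cyclohex-3-en-1-yl]acetaldehyde
Product: 14 (2S,3R,6R)-2,3-dihydroxy-9-isobutoxy-14-norchamigr-8-en-7-one [(6R,8S,9R)-8,9-dihydroxy-3-isobutoxy-5,5,9-trimethylspiro[5.5]undec-2-en-1-one; both hydroxyls on the C11 side of ring B]
Conditions: SmI2 (0.1 M in THF, 3 equiv), t-BuOH (3 equiv), THF, −78 °C to rt, slow addition of 13 at high dilution
Reagents that add atoms: none
Why: SmI2 transfers one electron to the C2 aldehyde, the most easily reduced carbonyl group, the resulting trivalent-samarium ketyl adds to the samarium-bound C3 ketone carbon, and a second electron and t-BuOH complete the diol. The closest known reaction type is the SmI2-mediated intramolecular pinacol coupling of 1,6-keto aldehydes to cis-cyclohexane-1,2-diols. Ring B closes in the 6-exo-trig mode by formation of C2–C3. The cis relation of the C2 and C3 oxygens follows from both being held on one samarium centre, and their relation to C6 follows from a chair in which quaternary C11, the C2 oxygen and the C15 methyl are equatorial while the flat C7 carbonyl carbon and the C3 oxygen are axial, which puts both oxygens on the C11 side (2S,3R). The step needs chemoselectivity for the two isolated carbonyl groups over C7=O, which the electron-rich and hard-to-reduce β-alkoxy enone secures, and it needs ring closure to outrun intermolecular coupling, which slow addition at high dilution secures.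

Step 8
Reactants: 14 (2S,3R,6R)-2,3-dihydroxy-9-isobutoxy-14-norchamigr-8-en-7-one
Product: 16 (2S,3R,6R)-2,3-dihydroxychamigr-7-en-9-one, via tertiary allylic alcohol 15 (not isolated)
Conditions: CH3Li (6 equiv), anhydrous CeCl3 (6 equiv), THF, −78 to 0 °C; then 10 % aq. HCl, rt
Reagents that add atoms: methyllithium, [Li]C; water, O
Why: In this Stork–Danheiser transposition the weakly basic organocerium reagent first deprotonates the two hydroxyls and then adds 1,2 to the hindered C7 carbonyl, and acid ionises the tertiary allylic alcohol and hydrolyses the enol ether to the C9 enone, which erases the transient C7 centre and leaves C2, C3 and C6 untouched.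

Step 9
Reactants: 16 (2S,3R,6R)-2,3-dihydroxychamigr-7-en-9-one
Product: 17 2,3-cyclic sulfite of 16 (2S,3R,6R; both epimers at sulfur)
Conditions: SOCl2, Et3N, CH2Cl2, 0 °C
Reagents that add atoms: thionyl chloride, O=S(Cl)Cl
Why: A cis-1,2-diol closes with SOCl2 and base to the five-membered cyclic sulfite faster than the tertiary hydroxyl is dehydrated, and because no C–O bond is broken C2 and C3 are retained (the sulfur epimers converge in step 10).

Step 10
Reactants: 17 2,3-cyclic sulfite
Product: 18 2,3-cyclic sulfate of 16 (2S,3R,6R)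
Conditions: RuCl3·xH2O (1 mol %), NaIO4, MeCN/CH2Cl2/H2O, 0 °C, short contact
Reagents that add atoms: sodium periodate, [Na+].[O-]I(=O)(=O)=O
Why: Catalytic RuO4 generated from RuCl3 and NaIO4 oxidises sulfite sulfur to the sulfate within minutes at 0 °C, much faster than it attacks the electron-poor trisubstituted enone alkene.

Step 11
Reactants: 18 2,3-cyclic sulfate
Product: 20 (2R,3R,6R)-2-bromo-3-hydroxychamigr-7-en-9-one, via lithium bromo sulfate 19 (not isolated)
Conditions: LiBr (5 equiv), THF, rt to 50 °C; then 20 % aq. H2SO4, Et2O, rt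
Reagents that add atoms: lithium bromide, [Li+].[Br-]; water, O
Why: In the nucleophilic opening of a 1,2-cyclic sulfate, bromide attacks the secondary carbon C2 in an SN2 manner from the C7 side, anti to the C2–O bond, which inverts C2 to 2R, and the tertiary sulfate monoester is then hydrolysed by acid with the C3 configuration kept, whether sulfur–oxygen cleavage or bromine-assisted C–O ionisation operates.

Step 12
Reactants: 20 (2R,3R,6R)-2-bromo-3-hydroxychamigr-7-en-9-one
Product: 22 (2R,3R,6R)-2-bromo-3-chlorochamigr-7-en-9-one, via chlorosulfite 21 (not isolated)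
Conditions: SOCl2, CH2Cl2, 0 °C; then TiCl4 (10 mol %), 0 °C
Reagents that add atoms: thionyl chloride, O=S(Cl)Cl
Why: In this substitution of a β-bromo alcohol with neighbouring-group participation, the chlorosulfite ionises at tertiary C3, the C2 bromine bridges the face opposite the leaving oxygen, and chloride, also handed over from the departing chlorosulfite side by TiCl4, enters on the face that oxygen left, so C3 keeps its configuration (3R) and Br and Cl end trans.

Step 13
Reactants: 22 (2R,3R,6R)-2-bromo-3-chlorochamigr-7-en-9-one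
Product: 24 (2R,3R,6S)-2-bromo-3-chloro-9-(trimethylsilyloxy)chamigra-7,9-diene, via lithium dienolate 23 (not isolated)
Conditions: LiN(i-Pr)2 added to 22 and Me3SiCl, THF, −78 °C; Et3N, pentane, aq. NaHCO3
Reagents that add atoms: chlorotrimethylsilane, C[Si](C)(C)Cl
Why: Kinetic α′-deprotonation of the enone at C10 (as with isophorone, whose α′ carbon also adjoins a gem-dimethyl carbon) and immediate O-silylation fix the enol regiochemistry toward C10, and at −78 °C amide-induced elimination of the ring B halides should not compete.

Step 14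
Reactants: 24 (2R,3R,6S)-2-bromo-3-chloro-9-(trimethylsilyloxy)chamigra-7,9-diene
Product: 25 (2R,3R,6S,10S)-2,10-dibromo-3-chlorochamigr-7-en-9-one
Conditions: NBS, NaHCO3, THF, −78 to 0 °C
Reagents that add atoms: N-bromosuccinimide, O=C1CCC(=O)N1Br
Why: In this electrophilic bromination of a silyl enol ether, bromine enters at C10, the terminus that regenerates the enone, and settles equatorial on ring A beside C11; C6 distinguishes the two faces only through its C1 and C5 arms, so the bias is expected to be small, and the 10S epimer (Br cis to C1) is therefore taken on after chromatography while the 10R epimer is returned to the epimer mixture by base-mediated enolisation (C11 carries no hydrogen, so no HBr can be lost).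

Step 15
Reactants: 25 (2R,3R,6S,10S)-2,10-dibromo-3-chlorochamigr-7-en-9-one
Product: 26 (2R,3R,6S,10S)-2,10-dibromo-9-(tert-butyldimethylsilyloxy)-3-chlorochamigra-7(14),8-diene
Conditions: t-BuMe2SiOTf, Et3N, CH2Cl2, 0 °C to rt
Reagents that add atoms: tert-butyldimethylsilyl triflate, CC(C)(C)[Si](C)(C)OS(=O)(=O)C(F)(F)F
Why: In this soft enolisation, O-silylation gives the oxocarbenium ion, from which Et3N should remove an exposed C14 methyl proton rather than the single C10 proton walled in by bromine and C11, giving the linearly conjugated silyloxy diene as is known for γ-enolisable enones such as steroidal 4-en-3-ones, so C10 is not touched.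

Step 16
Reactants: 26 (2R,3R,6S,10S)-2,10-dibromo-9-(tert-butyldimethylsilyloxy)-3-chlorochamigra-7(14),8-diene
Product: 28 (2R,3R,6S,10S)-2,10-dibromo-3-chlorochamigr-7(14)-en-9-one, via ammonium dienolate 27 (not isolated)
Conditions: Bu4NF/AcOH (premixed), THF, −78 °C; pH 7 buffer; crude ketone used at once
Reagents that add atoms: none
Why: Fluoride frees the dienolate, which acetic acid protonates under kinetic control at the α-carbon C8 (deconjugative protonation of a dienolate), leaving the exocyclic C7=C14 alkene, and at −78 °C protonation should outrun both bromide loss from C10 and reconjugation.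

Step 17
Reactants: 28 (2R,3R,6S,10S)-2,10-dibromo-3-chlorochamigr-7(14)-en-9-one
Product: 29 (2R,3R,6S,9R,10S)-2,10-dibromo-3-chlorochamigr-7(14)-en-9-ol (target)
Conditions: i-Bu2AlH, Et2O, −78 °C; aq. potassium sodium tartrate
Reagents that add atoms: none
Why: In this hydride reduction of a hindered cyclohexanone, the axial C11 methyl blocks the axial trajectory at C9, so hydride enters from the equatorial side and gives the axial 9R alcohol cis to the equatorial C10 bromine, and at −78 °C the alkyl halides and the alkene are inert.

## Compound list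

1 | dimedone | CC1(C)CC(=O)CC(=O)C1 | starting material
2 | 2-methylpropan-1-ol | CC(C)CO | starting material
3 | 3-isobutoxy-5,5-dimethylcyclohex-2-en-1-one | CC(C)COC1=CC(=O)CC(C)(C)C1 | intermediate
4 | 3-methylbut-3-en-1-ol | C=C(C)CCO | starting material
5 | 4-iodo-2-methylbut-1-ene | C=C(C)CCI | intermediate
6 | lithium cross-conjugated enolate of 3 | [Li]OC1=CC(C)(C)CC(OCC(C)C)=C1 | intermediate
7 | rac-3-isobutoxy-5,5-dimethyl-6-(3-methylbut-3-en-1-yl)cyclohex-2-en-1-one | O=C1C=C(OCC(C)C)CC(C)(C)C1CCC(C)=C | intermediate
8 | allyl chloroformate | C=CCOC(Cl)=O | starting material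
9 | lithium C6=C7 enolate of 7 | [Li]OC1=C(CCC(C)=C)C(C)(C)CC(OCC(C)C)=C1 | intermediate
10 | allyl 5-isobutoxy-3,3-dimethyl-2-(3-methylbut-3-en-1-yl)cyclohexa-1,5-dien-1-yl carbonate | C=CCOC(=O)OC1=C(CCC(C)=C)C(C)(C)CC(OCC(C)C)=C1 | intermediate
11 | (R)-6-allyl-3-isobutoxy-5,5-dimethyl-6-(3-methylbut-3-en-1-yl)cyclohex-2-en-1-one | O=C1C=C(OCC(C)C)CC(C)(C)[C@]1(CC=C)CCC(C)=C | intermediate
12 | (6R)-tetraol from dihydroxylation of both side-chain alkenes of 11 (mixture at the new carbinol carbons) | O=C1C=C(OCC(C)C)CC(C)(C)[C@]1(CC(O)CO)CCC(C)(O)CO | intermediate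
13 | (R)-2-[4-isobutoxy-6,6-dimethyl-2-oxo-1-(3-oxobutyl)cyclohex-3-en-1-yl]acetaldehyde | O=C1C=C(OCC(C)C)CC(C)(C)[C@]1(CC=O)CCC(C)=O | intermediate
14 | (2S,3R,6R)-2,3-dihydroxy-9-isobutoxy-14-norchamigr-8-en-7-one | O=C1C=C(OCC(C)C)CC(C)(C)[C@]12CC[C@@](C)(O)[C@@H](O)C2 | intermediate
15 | (2S,3R,6R)-9-isobutoxychamigr-8-ene-2,3,7-triol (either C7 epimer) | CC1(O)C=C(OCC(C)C)CC(C)(C)[C@]12CC[C@@](C)(O)[C@@H](O)C2 | intermediate
16 | (2S,3R,6R)-2,3-dihydroxychamigr-7-en-9-one | CC1=CC(=O)CC(C)(C)[C@]12CC[C@@](C)(O)[C@@H](O)C2 | intermediate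
17 | 2,3-cyclic sulfite of 16 (sulfur epimers) | CC1=CC(=O)CC(C)(C)[C@]12CC[C@@](C)(OS(=O)O3)[C@@H]3C2 | intermediate
18 | 2,3-cyclic sulfate of 16 | CC1=CC(=O)CC(C)(C)[C@]12CC[C@@](C)(OS(=O)(=O)O3)[C@@H]3C2 | intermediate
19 | lithium (2R,3R,6R)-2-bromo-9-oxochamigr-7-en-3-yl sulfate | CC1=CC(=O)CC(C)(C)[C@]12CC[C@@](C)(OS(=O)(=O)[O-])[C@H](Br)C2.[Li+] | intermediate
20 | (2R,3R,6R)-2-bromo-3-hydroxychamigr-7-en-9-one | CC1=CC(=O)CC(C)(C)[C@]12CC[C@@](C)(O)[C@H](Br)C2 | intermediate
21 | C3 chlorosulfite of 20 | CC1=CC(=O)CC(C)(C)[C@]12CC[C@@](C)(OS(=O)Cl)[C@H](Br)C2 | intermediate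
22 | (2R,3R,6R)-2-bromo-3-chlorochamigr-7-en-9-one | CC1=CC(=O)CC(C)(C)[C@]12CC[C@@](C)(Cl)[C@H](Br)C2 | intermediate
23 | lithium C9=C10 dienolate of 22 | CC1=CC(O[Li])=CC(C)(C)[C@]12CC[C@@](C)(Cl)[C@H](Br)C2 | intermediate
24 | (2R,3R,6S)-2-bromo-3-chloro-9-(trimethylsilyloxy)chamigra-7,9-diene | CC1=CC(O[Si](C)(C)C)=CC(C)(C)[C@]12CC[C@@](C)(Cl)[C@H](Br)C2 | intermediate
25 | (2R,3R,6S,10S)-2,10-dibromo-3-chlorochamigr-7-en-9-one | CC1=CC(=O)[C@@H](Br)C(C)(C)[C@]12CC[C@@](C)(Cl)[C@H](Br)C2 | intermediate
26 | (2R,3R,6S,10S)-2,10-dibromo-9-(tert-butyldimethylsilyloxy)-3-chlorochamigra-7(14),8-diene | C=C1C=C(O[Si](C)(C)C(C)(C)C)[C@@H](Br)C(C)(C)[C@]12CC[C@@](C)(Cl)[C@H](Br)C2 | intermediate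
27 | tetrabutylammonium dienolate from 26 | C=C1C=C([O-])[C@@H](Br)C(C)(C)[C@]12CC[C@@](C)(Cl)[C@H](Br)C2.CCCC[N+](CCCC)(CCCC)CCCC | intermediate
28 | (2R,3R,6S,10S)-2,10-dibromo-3-chlorochamigr-7(14)-en-9-one | C=C1CC(=O)[C@@H](Br)C(C)(C)[C@]12CC[C@@](C)(Cl)[C@H](Br)C2 | intermediate
29 | (2R,3R,6S,9R,10S)-2,10-dibromo-3-chlorochamigr-7(14)-en-9-ol | C=C1C[C@@H](O)[C@@H](Br)C(C)(C)[C@]12CC[C@@](C)(Cl)[C@H](Br)C2 | target

## Step count and risks

Total step count: 17.
Longest linear sequence: 16 (steps 1 and 3–17, from dimedone).

**Step 7 (pinacol closure).** Facial selectivity relative to C6 may be poor. The Lewis-basic C7 carbonyl oxygen may join the samarium chelate and draw the C2 ketyl oxygen to the C7 side. Simple reduction of the aldehyde may also run ahead of ring closure.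

The fallback sets out from diene 11. Ring-closing metathesis with the second-generation Hoveyda–Grubbs catalyst (toluene, 60 °C) should join the allyl and 3-methylbut-3-enyl arms to the spiro alkene (6R)-9-isobutoxy-14-norchamigra-2,8-dien-7-one F1. Dihydroxylation with OsO4 (cat.) and N-methylmorpholine N-oxide in acetone/H2O should then attack the isolated C2=C3 alkene from the face opposite the pseudoaxial C7. This places both oxygens on the C11 side and comes back to the route at 14.

**Step 12 (C3 chloride with retention).** Ionisation at C3 may be followed by proton loss toward C4 or C15. The C3 configuration may also leak. The chair that sets C2–Br and C3–O antiperiplanar also places bromine syn-axial to C7, so it is poorly populated and bridging is weakened.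

The fallback sets out from enone diol 16 and removes both oxygens instead of exchanging them one by one.
- 1,1′-Thiocarbonyldiimidazole (toluene, reflux) should give the cyclic thionocarbonate F2.
- P(OMe)3 at reflux (Corey–Winter olefination) should give (6R)-chamigra-2,7-dien-9-one F3.
- Bu4N[BrCl2] in CH2Cl2 at low temperature should add Br and Cl anti and in the Markovnikov sense (Cl at tertiary C3) to the electron-rich C2=C3 alkene rather than to the enone.

This comes back to the route at 22, after separation from the diastereomer that arises from bromonium formation on the other face. Steps 9–12 are bypassed, which also covers a sluggish bromide opening in step 11.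

**Step 15 (extended enolisation).** Enolisation may run toward C10 instead of C14, with loss of the C10 configuration and no access to the exocyclic alkene.

The fallback sets out from bromo enone 25 and uses equilibrating enol esterification followed by deconjugative reduction. Isopropenyl acetate with p-TsOH (cat.) should give the linearly conjugated dienol acetate F4 under thermodynamic control. NaBH4 in EtOH/THF/H2O at 0 °C should then cleave the enol ester. The dienolate is protonated by the solvent at C8, and the unconjugated ketone is reduced before it can reconjugate, as in the classical conversion of steroidal 4-en-3-ones into 5-en-3-ols. This comes back to the route at 29.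

## Further compounds

F1 | step 7 | (6R)-9-isobutoxy-14-norchamigra-2,8-dien-7-one | O=C1C=C(OCC(C)C)CC(C)(C)[C@]12CCC(C)=CC2
F2 | step 12 | (2S,3R,6R)-2,3-cyclic thionocarbonate of 16 | CC1=CC(=O)CC(C)(C)[C@]12CC[C@@](C)(OC(=S)O3)[C@@H]3C2
F3 | step 12 | (6R)-chamigra-2,7-dien-9-one | CC1=CC(=O)CC(C)(C)[C@]12CCC(C)=CC2
F4 | step 15 | (2R,3R,6S,10S)-2,10-dibromo-3-chlorochamigra-7(14),8-dien-9-yl acetate | C=C1C=C(OC(C)=O)[C@@H](Br)C(C)(C)[C@]12CC[C@@](C)(Cl)[C@H](Br)C2
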